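## Retrosynthetic overview

1. The strategy rests on C10(O)–C11–C12(Me)=C13–C14(=O), a δ-oxygenated β-methyl enoate hidden between oxolane carbon C10 and the C12/C13 epoxide–C14 ketone; the oxolane (C7–C8–C9–C10–O) is read as a γ-lactone with C7 as carbonyl (cembrane numbering: C1 isopropylidene carbon, C15 its exocyclic carbon, C16 the CH2 that is functionalised, C4 acetate carbon).
2. C14 ketone and C1=C15 ⇐ oxidation and conjugation of a C14 carbinol / C1 isopropenyl pair; C4 acetate ⇐ tertiary alcohol; C6=C7 enol ether ⇐ Ramberg–Bäcklund contraction of a C6–SO2–C7 macrocycle.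
3. Macrocycle ⇐ intramolecular Nozaki–Hiyama allylation C14–C1 (12,13-epoxy aldehyde + C16 allylic bromide from (R)-linalool); epoxide ⇐ Sharpless epoxidation; C6–S–C7 ⇐ S-alkylation of a C7 anomeric thiolate by the linalool-derived C6 tosylate.
4. Lactone enoate C7–C14 ⇐ vinylogous Mukaiyama aldol (C10–C11) of the methyl senecioate silyl dienolate with methyl (S)-2-methyl-4-oxobutanoate, then lactonisation (O–C7).
5. Ring order: γ-lactone = oxolane (step 5) → epoxide (step 16) → sulfone macrocycle (step 20) → 14-membered carbocycle (step 22).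

Key step: step 5

Remark 1: the (S,S)-bisphosphoramide (binaphthyldiamine-derived, pentane-1,5-diyl tether) is specified on the premise that its (R,R)-antipode delivers silyl nucleophiles to the Re face of aldehydes; C10 (R) needs Si-face attack, so if the sense is the reverse the antipodal catalyst is used and nothing else changes.

Remark 2: C7 (steps 6–21) and C1/C14 (steps 20–25) are carried as epimer mixtures and later become sp2. The CIP label of C13 alternates (S in 22 and 26–32, R in 23–25, 33 and 34) without change of configuration.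

## Route

Step 1
Reactants: 1 (R)-4-benzyl-3-propanoyloxazolidin-2-one; 2 allyl iodide
Product: 3 (R)-4-benzyl-3-[(2S)-2-methylpent-4-enoyl]oxazolidin-2-one
Conditions: NaHMDS, THF, −78 °C; then 2, −78 → −45 °C
Reagents that add atoms: none
Why: Evans asymmetric alkylation: the chelated Z-sodium enolate is allylated on the face away from the benzyl group, which sets C8 (S).

Step 2
Reactants: 3 allylated imide
Product: 4 methyl (2S)-2-methylpent-4-enoate
Conditions: MeMgBr, MeOH, CH2Cl2, 0 °C (MeOMgBr in situ)
Reagents that add atoms: methoxymagnesium bromide (made from MeMgBr and MeOH), CO[Mg]Br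
Why: Transesterification of the N-acyl oxazolidinone at the exocyclic carbonyl by the weakly basic magnesium methoxide should remove the auxiliary without epimerising C8.

Step 3
Reactants: 4 methyl (2S)-2-methylpent-4-enoate
Product: 5 methyl (2S)-2-methyl-4-oxobutanoate
Conditions: O3, CH2Cl2, −78 °C; PPh3, −78 °C → rt
Reagents that add atoms: ozone, [O-][O+]=O
Why: Ozonolysis with reductive work-up cleaves the terminal alkene to the C10 aldehyde under neutral conditions that leave the α-methyl ester and C8 untouched.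

Step 4
Reactants: 6 methyl 3-methylbut-2-enoate (methyl senecioate)
Product: 7 tert-butyl[(1-methoxy-3-methylbuta-1,3-dien-1-yl)oxy]dimethylsilane
Conditions: LDA, THF, −78 °C; TBSCl, DMPU, −78 °C → rt
Reagents that add atoms: tert-butyldimethylsilyl chloride, CC(C)(C)[Si](C)(C)Cl
Why: Kinetic γ-deprotonation and O-silylation of the lithium dienolate (silyl ketene acetal formation) give the silyl dienolate, the TBS acetal being the robust variant used in SiCl4/Lewis-base catalysis.

Step 5
Reactants: 5 methyl (2S)-2-methyl-4-oxobutanoate; 7 TBS dienolate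
Product: 9 methyl (2E)-3-methyl-4-[(2R,4S)-4-methyl-5-oxooxolan-2-yl]but-2-enoate, via hydroxy diester 8 (not isolated)
Conditions: SiCl4 (1.1 equiv), (S,S)-bisphosphoramide (5 mol%), i-Pr2NEt (10 mol%), CH2Cl2, −72 °C; aq KF/NaHCO3; then PPTS (cat.), CH2Cl2, rt
Reagents that add atoms: none
Why: The phosphoramide-bound trichlorosilyl cation formed from SiCl4 activates the C10 aldehyde and the silyl dienolate attacks through its γ-carbon C11 in an open transition state, the C12=C13 bond re-forming in conjugation as the E-enoate while the silyl group leaves as TBSCl; this is the Lewis-base-catalysed, SiCl4-mediated vinylogous Mukaiyama aldol of ester-derived silyl dienolates. After the fluoride/bicarbonate work-up the C10 hydroxyl of 8 attacks the C7 methyl ester under PPTS (5-exo-trig acyl substitution, loss of methanol) and closes the γ-lactone that becomes the oxolane. C10 (R) is set by the catalyst through Si-face attack; the β-methyl centre C8 exerts only a weak 1,3-bias and is not touched, so the trans-3,5-disubstituted lactone should result. The step needs γ- over α-attack, secured by the hindered ketene-acetal terminus and the larger coefficient at C11, and E- over Z-geometry, secured by the open transition state; any Z isomer or C10 epimer is removed at the crystalline-lactone/chromatography stage.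

Step 6
Reactants: 9 lactone enoate
Product: 10 (3S,5R)-5-[(2E)-4-hydroxy-2-methylbut-2-en-1-yl]-3-methyloxolan-2-ol (C7 anomers)
Conditions: DIBAL-H (3.5 equiv), CH2Cl2, −78 °C; Rochelle salt
Reagents that add atoms: none
Why: DIBAL reduction at −78 °C stops at the lactol (stable aluminium hemiacetal) and takes the enoate by 1,2-reduction to the E-allylic alcohol.

Step 7
Reactants: 10 lactol allylic alcohol
Product: 11 (3S,5R)-5-[(2E)-4-(tert-butyldiphenylsilyloxy)-2-methylbut-2-en-1-yl]-3-methyloxolan-2-ol
Conditions: TBDPSCl (1.05 equiv), imidazole, CH2Cl2, 0 °C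
Reagents that add atoms: tert-butyldiphenylsilyl chloride, CC(C)(C)[Si](Cl)(c1ccccc1)c1ccccc1
Why: Selective silylation: the bulky chloride should react with the primary allylic C14 hydroxyl much faster than with the hindered hemiacetal hydroxyl.

Step 8
Reactants: 11 silyl-protected lactol
Product: 12 S-[(3S,5R)-5-[(2E)-4-(tert-butyldiphenylsilyloxy)-2-methylbut-2-en-1-yl]-3-methyloxolan-2-yl] ethanethioate (C7 anomers)
Conditions: AcSH (3 equiv), BF3·OEt2 (0.3 equiv), 4 Å MS, CH2Cl2, −40 → −20 °C
Reagents that add atoms: thioacetic acid, CC(=O)S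
Why: Lewis-acid anomeric substitution: the lactol ionises to the oxolanyl oxocarbenium ion, which is trapped at sulfur by excess thioacid faster than it can lose the C8 proton, while the allylic TBDPS ether tolerates BF3 at low temperature.

Step 9
Reactants: 13 (R)-linalool
Product: 14 (2E,6R)-2,6-dimethylocta-2,7-diene-1,6-diol ((E)-8-hydroxylinalool)
Conditions: SeO2 (cat.), t-BuOOH, salicylic acid (cat.), CH2Cl2, rt
Reagents that add atoms: tert-butyl hydroperoxide, CC(C)(C)OO
Why: Selenium dioxide allylic oxidation (ene reaction, then [2,3]-shift) hydroxylates the E-methyl group of the trisubstituted alkene, while the vinyl group has no allylic hydrogen and C4 is not touched.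

Step 10
Reactants: 14 (E)-8-hydroxylinalool
Product: 15 (3R,6E)-8-[(4-methoxybenzyl)oxy]-3,7-dimethylocta-1,6-dien-3-ol
Conditions: NaH (1.05 equiv), PMBCl, Bu4NI (cat.), THF/DMF, 0 °C
Reagents that add atoms: 4-methoxybenzyl chloride, COc1ccc(CCl)cc1
Why: Williamson etherification: with one equivalent of base the primary allylic alkoxide forms and is alkylated in preference to the hindered tertiary one.

Step 11
Reactants: 15 PMB ether
Product: 16 (3R,6E)-8-[(4-methoxybenzyl)oxy]-3,7-dimethyloct-6-ene-1,3-diol
Conditions: 9-BBN (2.2 equiv), THF, 0 °C → rt; NaOH, H2O2, 0 °C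
Reagents that add atoms: hydrogen peroxide, OO
Why: Hydroboration–oxidation: 9-BBN adds anti-Markovnikov to the monosubstituted vinyl group and ignores the trisubstituted alkene, giving the C6 primary alcohol.

Step 12
Reactants: 16 1,3-diol
Product: 17 (3R,6E)-3-hydroxy-8-[(4-methoxybenzyl)oxy]-3,7-dimethyloct-6-en-1-yl 4-methylbenzenesulfonate
Conditions: TsCl (1.1 equiv), Et3N, DMAP (cat.), CH2Cl2, 0 °C
Reagents that add atoms: 4-toluenesulfonyl chloride, Cc1ccc(cc1)S(=O)(=O)Cl
Why: Selective sulfonylation of the primary C6 hydroxyl; the tertiary C4 hydroxyl does not react under these conditions.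

Step 13
Reactants: 12 anomeric thioacetate; 17 tosylate
Product: 19 (3R,6E)-1-{[(3S,5R)-5-[(2E)-4-(tert-butyldiphenylsilyloxy)-2-methylbut-2-en-1-yl]-3-methyloxolan-2-yl]sulfanyl}-8-[(4-methoxybenzyl)oxy]-3,7-dimethyloct-6-en-3-ol, via sodium thiolate 18 (not isolated)
Conditions: 12, NaOMe (1.0 equiv), degassed MeOH, 0 °C; then 17, DMF, rt
Reagents that add atoms: none
Why: S-Deacetylation followed by SN2 S-alkylation: methoxide frees the anomeric thiolate, which displaces the primary tosylate and forms the C7–S–C6 link without acid and without touching the acid-labile linalool half.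

Step 14
Reactants: 19 thioether
Product: 20 the corresponding C6–SO2–C7 sulfone
Conditions: (NH4)6Mo7O24·4H2O (cat.), 30% H2O2, EtOH, 0 °C → rt
Reagents that add atoms: hydrogen peroxide, OO
Why: Molybdate-catalysed sulfide-to-sulfone oxidation is chemoselective for sulfur and should leave both trisubstituted alkenes, which carry no free allylic hydroxyl here, unchanged.

Step 15
Reactants: 20 sulfone
Product: 21 (3R,6E)-1-{[(3S,5R)-5-[(2E)-4-hydroxy-2-methylbut-2-en-1-yl]-3-methyloxolan-2-yl]sulfonyl}-8-[(4-methoxybenzyl)oxy]-3,7-dimethyloct-6-en-3-ol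
Conditions: TBAF, AcOH, THF, rt
Reagents that add atoms: none
Why: Buffered fluoride desilylation frees the C14 allylic alcohol without base-mediated elimination at the anomeric sulfone and without loss of the PMB ether.

Step 16
Reactants: 21 allylic alcohol
Product: 22 (12S,13S)-epoxy alcohol, side chain now [(2S,3S)-3-(hydroxymethyl)-2-methyloxiran-2-yl]methyl
Conditions: Ti(Oi-Pr)4 (0.3 equiv), L-(+)-DET (0.36 equiv), t-BuOOH, 4 Å MS, CH2Cl2, −20 °C
Reagents that add atoms: tert-butyl hydroperoxide, CC(C)(C)OO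
Why: Sharpless asymmetric epoxidation of a geraniol-type E-allylic alcohol: L-(+)-tartrate delivers oxygen to give the (2S,3S)-epoxy alcohol under reagent control, which sets C12 and C13, and the other alkene (not an allylic alcohol) and the sulfone are inert.

Step 17
Reactants: 22 epoxy alcohol
Product: 23 (12S,13R)-epoxy aldehyde, side chain [(2S,3R)-3-formyl-2-methyloxiran-2-yl]methyl
Conditions: Dess–Martin periodinane, NaHCO3, CH2Cl2, 0 °C → rt
Reagents that add atoms: none
Why: Dess–Martin oxidation of the primary epoxy alcohol under buffered conditions gives the non-enolisable α,β-epoxy aldehyde and does not touch the tertiary alcohol.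

Step 18
Reactants: 23 epoxy aldehyde PMB ether
Product: 24 epoxy aldehyde with free C16 allylic alcohol
Conditions: DDQ, CH2Cl2/pH 7 buffer, 0 °C
Reagents that add atoms: none
Why: Oxidative PMB cleavage by DDQ at neutral pH frees the C16 allylic alcohol without acid or base that would endanger the epoxy aldehyde.

Step 19
Reactants: 24 allylic alcohol
Product: 25 C16 allylic bromide (E), epoxy aldehyde retained
Conditions: PPh3, NBS, CH2Cl2, −30 °C; used at once
Reagents that add atoms: N-bromosuccinimide, O=C1CCC(=O)N1Br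
Why: Appel-type bromination through the alkoxyphosphonium ion converts the primary allylic alcohol by SN2 with retained alkene geometry, the tertiary alcohol and the aldehyde being much slower to react at low temperature.

Step 20
Reactants: 25 bromo aldehyde
Product: 26 macrocyclic sulfone diol: C14 carbinol, C1 isopropenyl, C4 tertiary alcohol, 12S,13S-epoxide
Conditions: CrCl2 (10 equiv), 4 Å MS, THF, slow addition to 2 mM, rt
Reagents that add atoms: none
Why: Intramolecular Nozaki–Hiyama allylation: the allylchromium(III) species adds to the aldehyde through its γ-carbon C1 in a six-membered transition state, forming C14–C1 with the isopropenyl group at C1 and closing the 14-membered ring (counted through the oxolane oxygen), as in related cembranoid ring closures.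

Step 21
Reactants: 26 macrocyclic diol
Product: 27 C14 triethylsilyl ether (C4 hydroxyl free)
Conditions: TESCl, imidazole, DMAP (cat.), DMF, rt
Reagents that add atoms: chlorotriethylsilane, CC[Si](Cl)(CC)CC
Why: Selective silylation of the secondary C14 hydroxyl over the tertiary one blocks Payne-type epoxide migration under the coming base treatment and reserves C4–OH for acetylation.

Step 22
Reactants: 27 macrocyclic sulfone
Product: 30 (6Z)-enol ether macrocycle with C14–OTES and C4–OH, via bromo sulfone 28 (not isolated), via episulfone 29 (not isolated)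
Conditions: BrCF2CF2Br, KOH/Al2O3, t-BuOH/CH2Cl2, 0 °C → rt; filtration through basic alumina
Reagents that add atoms: none
Why: Ramberg–Bäcklund reaction as established for S-glycoside dioxides: α-bromination, 1,3-elimination to the episulfone and loss of SO2 contract the ring to the 14-membered carbocycle and form the exocyclic C6=C7 enol ether, the 6Z isomer (C5 syn to the ring oxygen, away from the C8 methyl and on the shorter bridge to C10) being the expected major one.

Step 23
Reactants: 30 enol ether alcohol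
Product: 31 C4 acetate, C14–OTES
Conditions: Ac2O, Et3N, DMAP, CH2Cl2, rt → 35 °C
Reagents that add atoms: acetic anhydride, CC(=O)OC(C)=O
Why: DMAP-catalysed (Steglich-type) acetylation of the tertiary alcohol under basic conditions installs the C4 acetate and removes the hydroxyl before it can add to the C6=C7 enol ether.

Step 24
Reactants: 31 silyl ether
Product: 32 C14 alcohol
Conditions: TBAF, THF, 0 °C
Reagents that add atoms: none
Why: Fluoride desilylation of the secondary TES ether is compatible with the enol ether, the epoxide and the hindered tertiary acetate.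

Step 25
Reactants: 32 C14 alcohol
Product: 33 C14 ketone with C1 isopropenyl (β,γ-unsaturated epoxy ketone)
Conditions: Dess–Martin periodinane, pyridine, CH2Cl2, 0 °C → rt
Reagents that add atoms: none
Why: Dess–Martin oxidation buffered with pyridine gives the ketone without acid that would hydrolyse the enol ether, and removes the C14 stereocentre.

Step 26
Reactants: 33 β,γ-unsaturated ketone
Product: 34 CNP0162736.1 (target)
Conditions: DBU (0.5 equiv), CH2Cl2, rt
Reagents that add atoms: none
Why: Base-mediated isomerisation through the C1 dienolate moves the double bond into conjugation as the tetrasubstituted isopropylidene enone (the pulegone-type thermodynamic isomer) and removes the C1 stereocentre; the oxirane C13–H is not enolisable.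

## Compound list

1 | (R)-4-benzyl-3-propanoyloxazolidin-2-one | CCC(=O)N1[C@H](Cc2ccccc2)COC1=O | starting material
2 | allyl iodide | C=CCI | starting material
3 | (R)-4-benzyl-3-[(2S)-2-methylpent-4-enoyl]oxazolidin-2-one | C=CC[C@H](C)C(=O)N1[C@H](Cc2ccccc2)COC1=O | intermediate
4 | methyl (2S)-2-methylpent-4-enoate | COC(=O)[C@@H](C)CC=C | intermediate
5 | methyl (2S)-2-methyl-4-oxobutanoate | COC(=O)[C@@H](C)CC=O | intermediate
6 | methyl 3-methylbut-2-enoate | COC(=O)C=C(C)C | starting material
7 | tert-butyl[(1-methoxy-3-methylbuta-1,3-dien-1-yl)oxy]dimethylsilane | C=C(C)C=C(OC)O[Si](C)(C)C(C)(C)C | intermediate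
8 | dimethyl (2S,4R,6E)-4-hydroxy-2,6-dimethyloct-6-enedioate | COC(=O)[C@@H](C)C[C@@H](O)C/C(C)=C/C(=O)OC | intermediate
9 | methyl (2E)-3-methyl-4-[(2R,4S)-4-methyl-5-oxooxolan-2-yl]but-2-enoate | O=C1O[C@H](C[C@@H]1C)C/C(C)=C/C(=O)OC | intermediate
10 | (3S,5R)-5-[(2E)-4-hydroxy-2-methylbut-2-en-1-yl]-3-methyloxolan-2-ol | OC1O[C@H](C[C@@H]1C)C/C(C)=C/CO | intermediate
11 | (3S,5R)-5-[(2E)-4-(tert-butyldiphenylsilyloxy)-2-methylbut-2-en-1-yl]-3-methyloxolan-2-ol | OC1O[C@H](C[C@@H]1C)C/C(C)=C/CO[Si](c2ccccc2)(c2ccccc2)C(C)(C)C | intermediate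
12 | S-[(3S,5R)-5-[(2E)-4-(tert-butyldiphenylsilyloxy)-2-methylbut-2-en-1-yl]-3-methyloxolan-2-yl] ethanethioate | CC(=O)SC1O[C@H](C[C@@H]1C)C/C(C)=C/CO[Si](c2ccccc2)(c2ccccc2)C(C)(C)C | intermediate
13 | (R)-linalool | O[C@@](CCC=C(C)C)(C)C=C | starting material
14 | (2E,6R)-2,6-dimethylocta-2,7-diene-1,6-diol | O[C@@](CC/C=C(\C)CO)(C)C=C | intermediate
15 | (3R,6E)-8-[(4-methoxybenzyl)oxy]-3,7-dimethylocta-1,6-dien-3-ol | O[C@@](CC/C=C(\C)COCc1ccc(OC)cc1)(C)C=C | intermediate
16 | (3R,6E)-8-[(4-methoxybenzyl)oxy]-3,7-dimethyloct-6-ene-1,3-diol | O[C@@](CC/C=C(\C)COCc1ccc(OC)cc1)(C)CCO | intermediate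
17 | (3R,6E)-3-hydroxy-8-[(4-methoxybenzyl)oxy]-3,7-dimethyloct-6-en-1-yl 4-methylbenzenesulfonate | O[C@@](CC/C=C(\C)COCc1ccc(OC)cc1)(C)CCOS(=O)(=O)c1ccc(C)cc1 | intermediate
18 | sodium (3S,5R)-5-[(2E)-4-(tert-butyldiphenylsilyloxy)-2-methylbut-2-en-1-yl]-3-methyloxolane-2-thiolate | [Na+].[S-]C1O[C@H](C[C@@H]1C)C/C(C)=C/CO[Si](c2ccccc2)(c2ccccc2)C(C)(C)C | intermediate
19 | C7–S–C6 thioether (C14–OTBDPS, C16–OPMB, C4–OH) | O[C@@](CC/C=C(\C)COCc1ccc(OC)cc1)(C)CCSC2O[C@H](C[C@@H]2C)C/C(C)=C/CO[Si](c3ccccc3)(c3ccccc3)C(C)(C)C | intermediate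
20 | C7–SO2–C6 sulfone (C14–OTBDPS, C16–OPMB, C4–OH) | O[C@@](CC/C=C(\C)COCc1ccc(OC)cc1)(C)CCS(=O)(=O)C2O[C@H](C[C@@H]2C)C/C(C)=C/CO[Si](c3ccccc3)(c3ccccc3)C(C)(C)C | intermediate
21 | sulfone with free C14 allylic alcohol | O[C@@](CC/C=C(\C)COCc1ccc(OC)cc1)(C)CCS(=O)(=O)C2O[C@H](C[C@@H]2C)C/C(C)=C/CO | intermediate
22 | (12S,13S)-epoxy alcohol sulfone | O[C@@](CC/C=C(\C)COCc1ccc(OC)cc1)(C)CCS(=O)(=O)C2O[C@H](C[C@@H]2C)C[C@]3(C)O[C@H]3CO | intermediate
23 | (12S,13R)-epoxy aldehyde sulfone, C16–OPMB | O[C@@](CC/C=C(\C)COCc1ccc(OC)cc1)(C)CCS(=O)(=O)C2O[C@H](C[C@@H]2C)C[C@]3(C)O[C@H]3C=O | intermediate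
24 | epoxy aldehyde sulfone, C16–OH | O[C@@](CC/C=C(\C)CO)(C)CCS(=O)(=O)C2O[C@H](C[C@@H]2C)C[C@]3(C)O[C@H]3C=O | intermediate
25 | epoxy aldehyde sulfone, C16–Br | O[C@@](CC/C=C(\C)CBr)(C)CCS(=O)(=O)C2O[C@H](C[C@@H]2C)C[C@]3(C)O[C@H]3C=O | intermediate
26 | macrocyclic sulfone diol (C14–OH, C1 isopropenyl, C4–OH) | O[C@@]1(C)CCS(=O)(=O)C2O[C@H](C[C@@H]2C)C[C@]3(C)O[C@H]3C(O)C(C(C)=C)CC1 | intermediate
27 | macrocyclic sulfone, C14–OTES | O[C@@]1(C)CCS(=O)(=O)C2O[C@H](C[C@@H]2C)C[C@]3(C)O[C@H]3C(O[Si](CC)(CC)CC)C(C(C)=C)CC1 | intermediate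
28 | C6-bromo sulfone | O[C@@]1(C)CC(Br)S(=O)(=O)C2O[C@H](C[C@@H]2C)C[C@]3(C)O[C@H]3C(O[Si](CC)(CC)CC)C(C(C)=C)CC1 | intermediate
29 | C6/C7 episulfone (thiirane 1,1-dioxide) | O[C@@]1(C)CC2S(=O)(=O)C23O[C@H](C[C@@H]3C)C[C@]4(C)O[C@H]4C(O[Si](CC)(CC)CC)C(C(C)=C)CC1 | intermediate
30 | (6Z)-enol ether macrocycle, C4–OH, C14–OTES | O[C@@]1(C)C/C=C2\O[C@H](C[C@@H]2C)C[C@]3(C)O[C@H]3C(O[Si](CC)(CC)CC)C(C(C)=C)CC1 | intermediate
31 | C4 acetate, C14–OTES | CC(=O)O[C@@]1(C)C/C=C2\O[C@H](C[C@@H]2C)C[C@]3(C)O[C@H]3C(O[Si](CC)(CC)CC)C(C(C)=C)CC1 | intermediate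
32 | C4 acetate, C14–OH | CC(=O)O[C@@]1(C)C/C=C2\O[C@H](C[C@@H]2C)C[C@]3(C)O[C@H]3C(O)C(C(C)=C)CC1 | intermediate
33 | C14 ketone, C1 isopropenyl | CC(=O)O[C@@]1(C)C/C=C2\O[C@H](C[C@@H]2C)C[C@]3(C)O[C@H]3C(=O)C(C(C)=C)CC1 | intermediate
34 | CNP0162736.1 | CC(=O)O[C@@]1(C)C/C=C2\O[C@H](C[C@@H]2C)C[C@]2(C)O[C@H]2C(=O)C(=C(C)C)CC1 | target

## Summary and risks

Total step count: 26. Longest linear sequence: 21 steps (1–3, 5–8, 13–26).

Steps most likely to fail:

**Step 5 (key step).** The aliphatic aldehyde may be held back as its α-chloro silyl ether so that addition is slow; the catalyst may not fully override the β-methyl bias (C10 epimer); part of the enoate may form with Z geometry. Fallback, from 5 back to 9, with reagent-controlled allylboration in place of the aldol: 5 is treated with (−)-Ipc2B(2-methylallyl) (Si-face selective; Et2O, −78 °C; NaBO3 work-up) to give methyl (2S,4R)-4-hydroxy-2,6-dimethylhept-6-enoate F1, which closes with PPTS to (3S,5R)-3-methyl-5-(2-methylprop-2-en-1-yl)oxolan-2-one F2. Ozonolysis (O3; PPh3) gives (3S,5R)-3-methyl-5-(2-oxopropyl)oxolan-2-one F3, and Horner–Wadsworth–Emmons olefination with trimethyl phosphonoacetate/NaH in THF gives the trisubstituted enoate, whose E isomer, separated from Z, is 9.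

**Step 22.** Epimerisation at the halosulfone/episulfone stage may give the 6E enol ether; bromination or elimination may occur at other acidic sites; hydroxide may attack or shift the epoxide. Fallback, from 20 back to 32, with the enol ether made before ring closure so that isomers can be separated on a simple compound:
- DDQ on 20 gives the C16 alcohol sulfone F4.
- The same Ramberg–Bäcklund conditions give the acyclic (6Z)-enol ether diol F5.
- Ac2O/DMAP/Et3N gives the C4,C16-diacetate F6.
- TBAF gives the C14 allylic alcohol F7.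
- Sharpless epoxidation with L-(+)-DET gives the epoxy alcohol F8.
- Dess–Martin/pyridine gives the epoxy aldehyde F9.
- The ring is closed by Pd(PPh3)4/InI umpolung allylation of the C16 allylic acetate (γ-attack at C1, high dilution), which gives 32.

**Step 20.** Chromium salts may reduce or open the α,β-epoxy aldehyde; the C4 hydroxyl may close onto the allylic bromide by SN2' before metalation; oligomers may form. Fallback, from 24 back to 26, with the allyl nucleophile generated catalytically from a stable precursor instead of from a preformed bromide and stoichiometric Cr(II): 24 with ClCO2Me/pyridine gives the C16 allylic methyl carbonate F10, and Pd(PPh3)4/InI in THF under high dilution converts the π-allylpalladium into an allylindium that adds through C1 to the aldehyde, giving 26.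

## Further compounds

F1 | step 5 | methyl (2S,4R)-4-hydroxy-2,6-dimethylhept-6-enoate | COC(=O)[C@@H](C)C[C@@H](O)CC(C)=C
F2 | step 5 | (3S,5R)-3-methyl-5-(2-methylprop-2-en-1-yl)oxolan-2-one | O=C1O[C@H](C[C@@H]1C)CC(C)=C
F3 | step 5 | (3S,5R)-3-methyl-5-(2-oxopropyl)oxolan-2-one | O=C1O[C@H](C[C@@H]1C)CC(C)=O
F4 | step 22 | sulfone 20 with free C16 allylic alcohol (C14–OTBDPS) | O[C@@](CC/C=C(\C)CO)(C)CCS(=O)(=O)C2O[C@H](C[C@@H]2C)C/C(C)=C/CO[Si](c3ccccc3)(c3ccccc3)C(C)(C)C
F5 | step 22 | acyclic (6Z)-enol ether diol (C4–OH, C16–OH, C14–OTBDPS) | O[C@@](CC/C=C(\C)CO)(C)C/C=C2\O[C@H](C[C@@H]2C)C/C(C)=C/CO[Si](c3ccccc3)(c3ccccc3)C(C)(C)C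
F6 | step 22 | acyclic enol ether C4,C16-diacetate (C14–OTBDPS) | CC(=O)O[C@@](CC/C=C(\C)COC(C)=O)(C)C/C=C2\O[C@H](C[C@@H]2C)C/C(C)=C/CO[Si](c3ccccc3)(c3ccccc3)C(C)(C)C
F7 | step 22 | acyclic enol ether diacetate with free C14 allylic alcohol | CC(=O)O[C@@](CC/C=C(\C)COC(C)=O)(C)C/C=C2\O[C@H](C[C@@H]2C)C/C(C)=C/CO
F8 | step 22 | acyclic enol ether diacetate (12S,13S)-epoxy alcohol | CC(=O)O[C@@](CC/C=C(\C)COC(C)=O)(C)C/C=C2\O[C@H](C[C@@H]2C)C[C@]3(C)O[C@H]3CO
F9 | step 22 | acyclic enol ether diacetate (12S,13R)-epoxy aldehyde | CC(=O)O[C@@](CC/C=C(\C)COC(C)=O)(C)C/C=C2\O[C@H](C[C@@H]2C)C[C@]3(C)O[C@H]3C=O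
F10 | step 20 | C16 allylic methyl carbonate of 24 | O[C@@](CC/C=C(\C)COC(=O)OC)(C)CCS(=O)(=O)C2O[C@H](C[C@@H]2C)C[C@]3(C)O[C@H]3C=O
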